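Flavan numbering is used: O1, C2, C3, C4, C4a, C5–C8, C8a; ring A is the benzo ring, ring B the 2-aryl group, ring C the pyran ring. The first cuts take the C8 diketone back to a diarylalkyne, then break C8–C(sp) to give an 8-iodoflavan and an arylacetylene.
The next cut is C3–C4 of ring C. Placing an NH between C3 and C4 gives a seven-membered 1,4-benzoxazepine, which is cut at N–C4 (imine of a formyl group) and at O1–C8a (SNAr on a 2-fluorobenzaldehyde).
Enabling feature: C3–C4 is the only bond of ring C between two CH2 groups. C4 is benzylic to ring A, and its radical is stabilised by O1, O5 and O7, which sit ortho/para to C4a. C2 lies outside this bond. Loss of N2 from the isodiazene of the cyclic amine therefore joins two carbons that were both electrophiles (formyl C4, phenacyl C3).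
Forward order: ring A aldehyde + ring B azido alcohol → aryl ether → seven-membered ring → contraction to ring C → benzyl-to-silyl exchange → C8 iodination → Sonogashira coupling → alkyne oxidation → desilylation.
Stereochemistry: C2 comes from asymmetric transfer hydrogenation of an α-azido ketone. Its C–O bond is never broken afterwards, and it is a spectator in the ring contraction.

Key step: step 7

Remark: the target is handled as the open 1,2-diketone drawn; its ring-chain tautomer with the C7 hydroxyl (a 2-hydroxybenzofuran-3-one) is the same substance in equilibrium. Compounds 1, 5, 12 and 19 are taken as commercial.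

Step 1
Reactants: 1 5-fluororesorcinol
Product: 2 1,3-bis(benzyloxy)-5-fluorobenzene
Conditions: BnBr, K2CO3, DMF, 50 °C
Reagents that add atoms: benzyl bromide, BrCc1ccccc1
Why: Williamson ether synthesis; both phenoxides are alkylated and the unactivated aryl fluoride is inert to carbonate.

Step 2
Reactants: 2 1,3-bis(benzyloxy)-5-fluorobenzene
Product: 4 2,4-bis(benzyloxy)-6-fluorobenzaldehyde, via iminium chloride 3 (not isolated)
Conditions: POCl3, DMF, 0 to 70 °C; then aq NaOAc
Reagents that add atoms: N,N-dimethylformamide, CN(C)C=O; water, O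
Why: Vilsmeier–Haack formylation; the chloroiminium ion should attack para to one benzyloxy group and next to the small fluorine rather than the crowded site between the two benzyloxy groups, and hydrolysis of 3 gives the aldehyde.

Step 3
Reactants: 5 2-bromo-1-[4-(benzyloxy)phenyl]ethan-1-one
Product: 6 2-azido-1-[4-(benzyloxy)phenyl]ethan-1-one
Conditions: NaN3, acetone-H2O, rt
Reagents that add atoms: sodium azide, [Na+].[N-]=[N+]=[N-]
Why: SN2 displacement of an activated phenacyl bromide by azide.

Step 4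
Reactants: 6 2-azido-1-[4-(benzyloxy)phenyl]ethan-1-one
Product: 7 (R)-2-azido-1-[4-(benzyloxy)phenyl]ethan-1-ol
Conditions: RuCl[(S,S)-TsDPEN](p-cymene) (cat.), HCO2H-Et3N azeotrope, EtOAc, rt
Reagents that add atoms: none
Why: Noyori-type asymmetric transfer hydrogenation; the (S,S)-ligand delivers hydride in the same spatial sense as for acetophenone, which sets the future C2 (descriptor R here only because CH2N3 outranks aryl).

Step 5
Reactants: 7 (R)-2-azido-1-[4-(benzyloxy)phenyl]ethan-1-ol; 4 2,4-bis(benzyloxy)-6-fluorobenzaldehyde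
Product: 8 (R)-2-{2-azido-1-[4-(benzyloxy)phenyl]ethoxy}-4,6-bis(benzyloxy)benzaldehyde
Conditions: NaH, DMF, 0 °C; then 4, 0 to 50 °C
Reagents that add atoms: none
Why: Nucleophilic aromatic substitution (addition–elimination) of the fluoride ortho to the formyl group, with both benzyloxy groups meta to the reacting carbon; only the O–H bond of 7 is broken, so C2 keeps its configuration.

Step 6
Reactants: 8 (R)-2-{2-azido-1-[4-(benzyloxy)phenyl]ethoxy}-4,6-bis(benzyloxy)benzaldehyde
Product: 11 (R)-6,8-bis(benzyloxy)-2-[4-(benzyloxy)phenyl]-2,3,4,5-tetrahydro-1,4-benzoxazepine, via iminophosphorane 9 (not isolated), via cyclic imine 10 (not isolated)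
Conditions: PPh3, THF, rt then 60 °C; then MeOH, NaBH4, 0 °C
Reagents that add atoms: none
Why: Staudinger reaction, intramolecular aza-Wittig closure of the seven-membered ring and borohydride reduction of the conjugated imine in one pot; C2 is not involved.

Step 7
Reactants: 11 (R)-6,8-bis(benzyloxy)-2-[4-(benzyloxy)phenyl]-2,3,4,5-tetrahydro-1,4-benzoxazepine; 12 N-(benzyloxy)-N-(pivaloyloxy)-4-(trifluoromethyl)benzamide
Product: 15 (S)-5,7-bis(benzyloxy)-2-[4-(benzyloxy)phenyl]chroman, via N-aminoamide adduct 13 (not isolated), via isodiazene 14 (not isolated)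
Conditions: 12 (1.5 equiv), THF, 45 °C
Reagents that add atoms: none
Why: The secondary amine 11 displaces pivalate at the nitrogen of the anomeric amide 12 to give 13, whose benzyloxy group shifts from N to the acyl carbon (HERON-type rearrangement), releasing benzyl 4-(trifluoromethyl)benzoate and the isodiazene 14; 14 loses N2 by homolysis, starting at the weak benzylic C4–N bond, and the C3/C4 radical pair collapses to the C3–C4 bond. The closest known reaction type is the nitrogen deletion of secondary benzylic amines with anomeric amides through 1,1-diazenes, which is established for the ring contraction of cyclic benzylic amines. The six-membered ring closes by intramolecular recombination of a singlet 1,6-biradical held together by the C2–O1–C8a–C4a tether, so no polar exo or endo mode applies and the seven-membered ring loses exactly its nitrogen atom. No stereocentre is formed: none of the four bonds of C2 is broken, and the descriptor changes from R to S only because C3 no longer carries nitrogen. The step needs recombination to outrun β-scission of the C2–O1 bond at the C3 radical (ring opening and re-addition would erode enantiopurity), hydrogen transfer, and tautomerisation of 14 to a hydrazone. The tether, the singlet spin state, the stabilisation of the C4 radical by the ortho/para oxygens of ring A and the low temperature should secure this.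

Step 8
Reactants: 15 (S)-5,7-bis(benzyloxy)-2-[4-(benzyloxy)phenyl]chroman
Product: 16 (S)-2-(4-hydroxyphenyl)chroman-5,7-diol
Conditions: H2 (1 atm), Pd/C, EtOAc-MeOH, rt
Reagents that add atoms: none
Why: Catalytic hydrogenolysis of the three primary benzyl aryl ethers, done here because it would not tolerate the later iodide, alkyne or diketone; the cyclic C2–O1 ether of flavans survives such mild conditions.

Step 9
Reactants: 16 (S)-2-(4-hydroxyphenyl)chroman-5,7-diol
Product: 17 (S)-5,7-bis(tert-butyldimethylsilyloxy)-2-[4-(tert-butyldimethylsilyloxy)phenyl]chroman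
Conditions: TBSCl, imidazole, DMF, rt
Reagents that add atoms: tert-butyldimethylsilyl chloride, CC(C)(C)[Si](C)(C)Cl
Why: Standard silylation of phenols; the silyl ethers keep ring A electron-rich and can be removed at the end without acid, base, Lewis acid or hydrogen.

Step 10
Reactants: 17 (S)-5,7-bis(tert-butyldimethylsilyloxy)-2-[4-(tert-butyldimethylsilyloxy)phenyl]chroman
Product: 18 (S)-8-iodo-5,7-bis(tert-butyldimethylsilyloxy)-2-[4-(tert-butyldimethylsilyloxy)phenyl]chroman
Conditions: NIS (1 equiv), CH2Cl2, -20 to 0 °C, dark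
Reagents that add atoms: N-iodosuccinimide, O=C1CCC(=O)N1I
Why: Electrophilic aromatic iodination of the most electron-rich ring; C8 lies between the tied-back O1 and one silyloxy group whereas C6 is shielded by two bulky silyloxy groups, in line with the known C8 halogenation of 5,7-di-O-protected flavans.

Step 11
Reactants: 18 (S)-8-iodo-5,7-bis(tert-butyldimethylsilyloxy)-2-[4-(tert-butyldimethylsilyloxy)phenyl]chroman; 19 tert-butyl(4-ethynylphenoxy)dimethylsilane
Product: 20 (S)-8-{[4-(tert-butyldimethylsilyloxy)phenyl]ethynyl}-5,7-bis(tert-butyldimethylsilyloxy)-2-[4-(tert-butyldimethylsilyloxy)phenyl]chroman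
Conditions: PdCl2(PPh3)2 (cat.), CuI (cat.), Et3N-THF, 60 °C
Reagents that add atoms: none
Why: Sonogashira coupling; 2,6-dioxygenated aryl iodides couple with the slim copper acetylide despite the ortho groups, and aryl silyl ethers tolerate the amine.

Step 12
Reactants: 20 (S)-8-{[4-(tert-butyldimethylsilyloxy)phenyl]ethynyl}-5,7-bis(tert-butyldimethylsilyloxy)-2-[4-(tert-butyldimethylsilyloxy)phenyl]chroman
Product: 21 1-{(S)-5,7-bis(tert-butyldimethylsilyloxy)-2-[4-(tert-butyldimethylsilyloxy)phenyl]chroman-8-yl}-2-[4-(tert-butyldimethylsilyloxy)phenyl]ethane-1,2-dione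
Conditions: KMnO4, NaHCO3, MgSO4, acetone-H2O, 0 °C to rt
Reagents that add atoms: potassium permanganate, [K+].[O-][Mn](=O)(=O)=O
Why: Buffered permanganate oxidation of a diarylalkyne to a benzil; this concerted oxidant avoids the electrophile-induced cyclisation of ortho-oxygenated arylalkynes to benzofurans that iodine or divalent palladium could trigger.

Step 13
Reactants: 21 1-{(S)-5,7-bis(tert-butyldimethylsilyloxy)-2-[4-(tert-butyldimethylsilyloxy)phenyl]chroman-8-yl}-2-[4-(tert-butyldimethylsilyloxy)phenyl]ethane-1,2-dione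
Product: 22 1-[(2S)-5,7-dihydroxy-2-(4-hydroxyphenyl)-3,4-dihydro-2H-chromen-8-yl]-2-(4-hydroxyphenyl)ethane-1,2-dione
Conditions: Et3N·3HF, THF, 0 °C to rt
Reagents that add atoms: none
Why: Fluoride-mediated desilylation in a slightly acidic medium; no free 4'-phenoxide is formed, so ring C cannot open through a para-quinone methide and C2 should stay intact, and the diketone is untouched.

Compound list
1 | 5-fluororesorcinol | Oc1cc(O)cc(F)c1 | starting material
2 | 1,3-bis(benzyloxy)-5-fluorobenzene | Fc1cc(OCc2ccccc2)cc(OCc2ccccc2)c1 | intermediate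
3 | [2,4-bis(benzyloxy)-6-fluorobenzylidene]dimethylammonium chloride (not isolated) | C[N+](C)=Cc1c(F)cc(OCc2ccccc2)cc1OCc1ccccc1.[Cl-] | intermediate
4 | 2,4-bis(benzyloxy)-6-fluorobenzaldehyde | O=Cc1c(F)cc(OCc2ccccc2)cc1OCc1ccccc1 | intermediate
5 | 2-bromo-1-[4-(benzyloxy)phenyl]ethan-1-one | O=C(CBr)c1ccc(OCc2ccccc2)cc1 | starting material
6 | 2-azido-1-[4-(benzyloxy)phenyl]ethan-1-one | O=C(CN=[N+]=[N-])c1ccc(OCc2ccccc2)cc1 | intermediate
7 | (R)-2-azido-1-[4-(benzyloxy)phenyl]ethan-1-ol | O[C@H](c1ccc(OCc2ccccc2)cc1)CN=[N+]=[N-] | intermediate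
8 | (R)-2-{2-azido-1-[4-(benzyloxy)phenyl]ethoxy}-4,6-bis(benzyloxy)benzaldehyde | O=Cc1c(OCc2ccccc2)cc(OCc2ccccc2)cc1O[C@H](c1ccc(OCc2ccccc2)cc1)CN=[N+]=[N-] | intermediate
9 | iminophosphorane of 8 (not isolated) | O=Cc1c(OCc2ccccc2)cc(OCc2ccccc2)cc1O[C@H](c1ccc(OCc2ccccc2)cc1)CN=P(c1ccccc1)(c1ccccc1)c1ccccc1 | intermediate
10 | (R)-6,8-bis(benzyloxy)-2-[4-(benzyloxy)phenyl]-2,3-dihydro-1,4-benzoxazepine (not isolated) | C1=NC[C@@H](c2ccc(OCc3ccccc3)cc2)Oc2cc(OCc3ccccc3)cc(OCc3ccccc3)c21 | intermediate
11 | (R)-6,8-bis(benzyloxy)-2-[4-(benzyloxy)phenyl]-2,3,4,5-tetrahydro-1,4-benzoxazepine | C1NC[C@@H](c2ccc(OCc3ccccc3)cc2)Oc2cc(OCc3ccccc3)cc(OCc3ccccc3)c21 | intermediate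
12 | N-(benzyloxy)-N-(pivaloyloxy)-4-(trifluoromethyl)benzamide | O=C(c1ccc(cc1)C(F)(F)F)N(OCc1ccccc1)OC(=O)C(C)(C)C | starting material
13 | N-(benzyloxy)-N-[(R)-benzoxazepin-4-yl]-4-(trifluoromethyl)benzamide adduct of 11 (not isolated) | O=C(c1ccc(cc1)C(F)(F)F)N(OCc1ccccc1)N1Cc2c(OCc3ccccc3)cc(OCc3ccccc3)cc2O[C@H](c2ccc(OCc3ccccc3)cc2)C1 | intermediate
14 | isodiazene (1,1-diazene) of 11 (not isolated) | [N-]=[N+]1Cc2c(OCc3ccccc3)cc(OCc3ccccc3)cc2O[C@H](c2ccc(OCc3ccccc3)cc2)C1 | intermediate
15 | (S)-5,7-bis(benzyloxy)-2-[4-(benzyloxy)phenyl]chroman | C1C[C@@H](c2ccc(OCc3ccccc3)cc2)Oc2cc(OCc3ccccc3)cc(OCc3ccccc3)c21 | intermediate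
16 | (S)-2-(4-hydroxyphenyl)chroman-5,7-diol | C1C[C@@H](c2ccc(O)cc2)Oc2cc(O)cc(O)c21 | intermediate
17 | (S)-5,7-bis(tert-butyldimethylsilyloxy)-2-[4-(tert-butyldimethylsilyloxy)phenyl]chroman | C1C[C@@H](c2ccc(O[Si](C)(C)C(C)(C)C)cc2)Oc2cc(O[Si](C)(C)C(C)(C)C)cc(O[Si](C)(C)C(C)(C)C)c21 | intermediate
18 | (S)-8-iodo derivative of 17 | C1C[C@@H](c2ccc(O[Si](C)(C)C(C)(C)C)cc2)Oc2c(I)c(O[Si](C)(C)C(C)(C)C)cc(O[Si](C)(C)C(C)(C)C)c21 | intermediate
19 | tert-butyl(4-ethynylphenoxy)dimethylsilane | C#Cc1ccc(O[Si](C)(C)C(C)(C)C)cc1 | starting material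
20 | (S)-8-(arylethynyl)flavan tetrasilyl ether | C1C[C@@H](c2ccc(O[Si](C)(C)C(C)(C)C)cc2)Oc2c(C#Cc3ccc(O[Si](C)(C)C(C)(C)C)cc3)c(O[Si](C)(C)C(C)(C)C)cc(O[Si](C)(C)C(C)(C)C)c21 | intermediate
21 | (S)-8-(arylglyoxyloyl)flavan tetrasilyl ether | C1C[C@@H](c2ccc(O[Si](C)(C)C(C)(C)C)cc2)Oc2c(C(=O)C(=O)c3ccc(O[Si](C)(C)C(C)(C)C)cc3)c(O[Si](C)(C)C(C)(C)C)cc(O[Si](C)(C)C(C)(C)C)c21 | intermediate
22 | 1-[(2S)-5,7-dihydroxy-2-(4-hydroxyphenyl)-3,4-dihydro-2H-chromen-8-yl]-2-(4-hydroxyphenyl)ethane-1,2-dione | O=C(C(=O)c1c(O)cc(O)c2c1O[C@H](c1ccc(O)cc1)CC2)c1ccc(O)cc1 | target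

Total step count: 13. Longest linear sequence: 11 steps (1 → 2 → 4 → 8 → 11 → 15 → 16 → 17 → 18 → 20 → 21 → 22; the branch from 5 is equally long).

Steps most likely to fail

Step 7. The C3 radical may expel the aryloxy group by β-scission of C2–O1 before it recombines, which opens the ring and erodes enantiopurity on re-addition. The isodiazene may tautomerise to a hydrazone, or N-amination may be slow. The fallback sets out from 4 and comes back at 15; it makes ring C by a polar C–O closure instead of a radical C–C closure.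
- SNAr of 4 with KOH in DMSO-H2O should give 2,4-bis(benzyloxy)-6-hydroxybenzaldehyde F1.
- Claisen–Schmidt condensation of F1 with commercial 4'-(benzyloxy)acetophenone (KOH, EtOH) should give (E)-3-[2,4-bis(benzyloxy)-6-hydroxyphenyl]-1-[4-(benzyloxy)phenyl]prop-2-en-1-one F2.
- Tandem transfer hydrogenation of C=C and C=O with RuCl[(R,R)-TsDPEN](p-cymene), HCO2Na, H2O-MeOH should give (R)-3-[2,4-bis(benzyloxy)-6-hydroxyphenyl]-1-[4-(benzyloxy)phenyl]propan-1-ol F3.
- Mitsunobu cyclisation (PPh3, DIAD, THF, 0 °C) closes O1–C2 with inversion to 15.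

Step 5. Three processes may slow or divert the substitution: hydride transfer from the secondary alkoxide to the aldehyde, reversible hemiacetal formation, and the low electrophilicity of the donor-substituted ring. The fallback sets out from 7 and comes back at 8; it reverses the order of the substitutions so that the chiral alkoxide meets the most activated ring.
- The sodium alkoxide of 7 and commercial 2,4,6-trifluorobenzaldehyde in THF-toluene at low temperature should give (R)-2-{2-azido-1-[4-(benzyloxy)phenyl]ethoxy}-4,6-difluorobenzaldehyde F4. Ortho attack is favoured by cation chelation to the formyl oxygen.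
- BnOH, NaH, DMF (rt to 60 °C) then replaces the two remaining activated fluorides to give 8.

Step 12. Over-oxidation may cleave the central C–C bond, permanganate may attack the benzylic C2–H or C4–H bonds, silyl groups may be lost in the aqueous medium, or the lipophilic substrate may dissolve poorly. The fallback sets out from 20 and comes back at 21; it raises the oxidation level stepwise.
- Semi-hydrogenation (H2, Pd/CaCO3 poisoned with Pb(OAc)2, quinoline) should give the (Z)-stilbene F5.
- Dihydroxylation (OsO4 cat., NMO, acetone-H2O) should give the 1,2-diol F6 as a mixture of carbinol epimers, which is of no consequence.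
- Double Swern oxidation (DMSO, (COCl)2, Et3N, -78 °C) should give 21 without glycol cleavage.

Further compounds
F1 | step 7 | 2,4-bis(benzyloxy)-6-hydroxybenzaldehyde | O=Cc1c(O)cc(OCc2ccccc2)cc1OCc1ccccc1
F2 | step 7 | (E)-3-[2,4-bis(benzyloxy)-6-hydroxyphenyl]-1-[4-(benzyloxy)phenyl]prop-2-en-1-one | O=C(/C=C/c1c(O)cc(OCc2ccccc2)cc1OCc1ccccc1)c1ccc(OCc2ccccc2)cc1
F3 | step 7 | (R)-3-[2,4-bis(benzyloxy)-6-hydroxyphenyl]-1-[4-(benzyloxy)phenyl]propan-1-ol | O[C@@H](c1ccc(OCc2ccccc2)cc1)CCc1c(O)cc(OCc2ccccc2)cc1OCc1ccccc1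
F4 | step 5 | (R)-2-{2-azido-1-[4-(benzyloxy)phenyl]ethoxy}-4,6-difluorobenzaldehyde | O=Cc1c(F)cc(F)cc1O[C@H](c1ccc(OCc2ccccc2)cc1)CN=[N+]=[N-]
F5 | step 12 | (S)-8-{(Z)-2-[4-(tert-butyldimethylsilyloxy)phenyl]ethenyl}flavan trisilyl ether | C1C[C@@H](c2ccc(O[Si](C)(C)C(C)(C)C)cc2)Oc2c(/C=C\c3ccc(O[Si](C)(C)C(C)(C)C)cc3)c(O[Si](C)(C)C(C)(C)C)cc(O[Si](C)(C)C(C)(C)C)c21
F6 | step 12 | 1-[(S)-flavan-8-yl]-2-arylethane-1,2-diol tetrasilyl ether (carbinol epimers) | C1C[C@@H](c2ccc(O[Si](C)(C)C(C)(C)C)cc2)Oc2c(C(O)C(O)c3ccc(O[Si](C)(C)C(C)(C)C)cc3)c(O[Si](C)(C)C(C)(C)C)cc(O[Si](C)(C)C(C)(C)C)c21
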